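**Retrosynthetic overview**
1. The strategy rests on the vicinal pair C7(OH)–C8(OAr). In the C7 ketone the only stereocentre is C8. Its hydrogen lies between the aroyl carbonyl on ring A (3,4,5-trimethoxyphenyl) and the ether oxygen of electron-poor ring B (2-methoxy-4-methoxycarbonylphenyl), so C8 is mobile in the ketone and frozen in the alcohol.
2. Last disconnection, C7–H: one asymmetric transfer hydrogenation under dynamic kinetic resolution converts the racemic α-aryloxy ketone into the (7S,8S)-threo alcohol.
3. C8–O(ring B): SN2 of methyl vanillate on the racemic α-bromo ketone. C8–Br: α-bromination of the propiophenone.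
4. C7–C8: ethyl Grignard addition to 3,4,5-trimethoxybenzaldehyde, then benzylic oxidation.
5. No ring is formed. Rings A and B are bought intact, and the bonds are made in the order C7–C8, C8–Br, C8–O, C7–H.

Key step: step 5

Assumption: neolignan numbering is used (C7 = carbinol carbon on ring A, C8 = ether-bearing carbon, C9 = methyl). RuCl[(R,R)-teth-TsDPEN] denotes the chlororuthenium complex of (1R,2R)-N-tosyl-N'-(3-phenylpropyl)-1,2-diphenylethane-1,2-diamine, whose tethered phenyl group is the η6 ligand.

Step 1
Reactants: 1 3,4,5-trimethoxybenzaldehyde; 2 ethylmagnesium bromide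
Product: 4 racemic 1-(3,4,5-trimethoxyphenyl)propan-1-ol, via bromomagnesium alkoxide 3 (not isolated)
Conditions: 2 (1.2 equiv), THF, 0 °C to rt; then sat. aq NH4Cl
Reagents that add atoms: none
Why: Grignard 1,2-addition to a non-enolisable aromatic aldehyde should form the C7–C8 bond cleanly, and the new C7 centre is racemic without consequence because step 2 removes it.

Step 2
Reactants: 4 racemic 1-(3,4,5-trimethoxyphenyl)propan-1-ol
Product: 5 1-(3,4,5-trimethoxyphenyl)propan-1-one
Conditions: activated MnO2 (10 equiv), CH2Cl2, rt
Reagents that add atoms: none
Why: Benzylic alcohol oxidation on activated MnO2 is selective for the ring-A-activated C7 carbinol, cannot carry a ketone further and leaves the aryl methyl ethers alone; the C7 stereocentre is erased and none is created.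

Step 3
Reactants: 5 1-(3,4,5-trimethoxyphenyl)propan-1-one
Product: 6 racemic 2-bromo-1-(3,4,5-trimethoxyphenyl)propan-1-one
Conditions: CuBr2 (2.1 equiv), EtOAc/CHCl3 1:1, reflux
Reagents that add atoms: copper dibromide CuBr2, [Cu+2].[Br-].[Br-]
Why: Heterogeneous α-bromination of an enolisable aryl ketone with CuBr2 passes bromine to the enol at C8 without a standing concentration of Br2, which should spare C2/C6 of electron-rich ring A and stop at the monobromide because 6 enolises more slowly; C8 is formed racemic, as wanted.

Step 4
Reactants: 6 racemic 2-bromo-1-(3,4,5-trimethoxyphenyl)propan-1-one; 7 methyl vanillate (methyl 4-hydroxy-3-methoxybenzoate)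
Product: 9 racemic methyl 3-methoxy-4-{[1-oxo-1-(3,4,5-trimethoxyphenyl)propan-2-yl]oxy}benzoate, via potassium phenoxide 8 (not isolated)
Conditions: K2CO3 (1.5 equiv), dry acetone, reflux
Reagents that add atoms: none
Why: Williamson-type SN2 etherification, in which the phenoxide of the fairly acidic 7 displaces bromide at C8, a carbon activated by the adjacent carbonyl, under carbonate conditions too mild to cleave the methyl ester; C8 stays racemic, which is the input step 5 requires.

Step 5
Reactants: 9 racemic methyl 3-methoxy-4-{[1-oxo-1-(3,4,5-trimethoxyphenyl)propan-2-yl]oxy}benzoate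
Product: 12 methyl 4-{[(1S,2S)-1-hydroxy-1-(3,4,5-trimethoxyphenyl)propan-2-yl]oxy}-3-methoxybenzoate, via achiral enol 10 (not isolated), via 8S ketone 11 (not isolated)
Conditions: RuCl[(R,R)-teth-TsDPEN] (0.5 mol%), Et3N (5 equiv), DBU (0.3 equiv), HCO2H (2 equiv, fed over 8 h), degassed MeCN, 40 °C, N2 sweep
Reagents that add atoms: none
Why: Formate converts the catalyst into its 18-electron Ru–H/N–H form, which passes hydride and proton to the C7 carbonyl in a concerted outer-sphere six-membered transition state while free amine interconverts the two C8 antipodes of 9 by way of enol 10, so both antipodes should end up as 12 through the faster-reacting 11; loss of CO2 makes the reduction irreversible and no ring is closed. The closest known reaction types are Noyori–Ikariya transfer hydrogenation with dynamic kinetic resolution of benzoin (to threo-hydrobenzoin), of α-alkoxy β-keto esters (to syn products) and of acyclic α-(alkoxycarbonylamino) alkyl aryl ketones in amine/formic acid, together with hydrogenative dynamic resolution of α-aryloxy ketones, and the present case differs in that C8–H has one carbonyl and one ether oxygen as its only activators. C7 is set by the catalyst: an attractive CH/π contact docks ring A beneath the η6-arene, so the (R,R) ligand sends hydride to the Re face of C7=O and gives 7S, the spatial sense in which the same ligand makes (S,S)-hydrobenzoin from benzil. C8 is set by relative rate: the outer-sphere catalyst offers no site for chelation, so the polar Felkin–Anh rotamer applies, with hydride arriving antiperiplanar to the C8–O bond, and on the catalyst-chosen face only 11 then turns C8–H instead of the C9 methyl toward the hydride path, which leads to the threo (syn) pair. Two selectivities are required: C8 epimerisation must stay ahead of hydride transfer to the 8R antipode, which rests on the C8–H acidity conferred by the ring A aroyl carbonyl and the oxygen of ester-bearing ring B and is backed by the low catalyst loading and by slow feeding of HCO2H so that DBU is not simply tied up as its formate salt, and 11 must react much faster than its mirror image, which rests on the Felkin–Anh bias pointing the same way as the aryl-directed facial choice. After reduction C8 can no longer epimerise, the enolate of 9 carries its aryloxy group on the enolate carbon itself and so has no β-leaving group to expel, and the absence of alkoxide and alcohol solvent should leave the methyl ester untouched.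

**Compound list**
1 | 3,4,5-trimethoxybenzaldehyde | COc1cc(C=O)cc(OC)c1OC | starting material
2 | ethylmagnesium bromide | CC[Mg]Br | starting material
3 | racemic bromomagnesium 1-(3,4,5-trimethoxyphenyl)propan-1-olate | CCC(O[Mg]Br)c1cc(OC)c(OC)c(OC)c1 | intermediate
4 | racemic 1-(3,4,5-trimethoxyphenyl)propan-1-ol | CCC(O)c1cc(OC)c(OC)c(OC)c1 | intermediate
5 | 1-(3,4,5-trimethoxyphenyl)propan-1-one | CCC(=O)c1cc(OC)c(OC)c(OC)c1 | intermediate
6 | racemic 2-bromo-1-(3,4,5-trimethoxyphenyl)propan-1-one | CC(Br)C(=O)c1cc(OC)c(OC)c(OC)c1 | intermediate
7 | methyl vanillate (methyl 4-hydroxy-3-methoxybenzoate) | COC(=O)c1ccc(O)c(OC)c1 | starting material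
8 | potassium 2-methoxy-4-(methoxycarbonyl)phenolate | COC(=O)c1ccc([O-])c(OC)c1.[K+] | intermediate
9 | racemic methyl 3-methoxy-4-{[1-oxo-1-(3,4,5-trimethoxyphenyl)propan-2-yl]oxy}benzoate | COC(=O)c1ccc(OC(C)C(=O)c2cc(OC)c(OC)c(OC)c2)c(OC)c1 | intermediate
10 | methyl 4-{[1-hydroxy-1-(3,4,5-trimethoxyphenyl)prop-1-en-2-yl]oxy}-3-methoxybenzoate (achiral enol of 9, C7=C8 geometry not defined) | COC(=O)c1ccc(OC(C)=C(O)c2cc(OC)c(OC)c(OC)c2)c(OC)c1 | intermediate
11 | methyl 3-methoxy-4-{[(2S)-1-oxo-1-(3,4,5-trimethoxyphenyl)propan-2-yl]oxy}benzoate (8S antipode of 9) | COC(=O)c1ccc(O[C@@H](C)C(=O)c2cc(OC)c(OC)c(OC)c2)c(OC)c1 | intermediate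
12 | methyl 4-{[(1S,2S)-1-hydroxy-1-(3,4,5-trimethoxyphenyl)propan-2-yl]oxy}-3-methoxybenzoate, (7S,8S)-threo, CNP0078566.1 | COC(=O)c1ccc(O[C@@H](C)[C@@H](O)c2cc(OC)c(OC)c(OC)c2)c(OC)c1 | target

Total step count: 5. Longest linear sequence: 5 steps (1 → 4 → 5 → 6 → 9 → 12).

**Steps most likely to fail**

Risk 1, step 5. Epimerisation at C8 may lag behind hydride transfer, because C8–H lacks a second carbonyl or aryl activator. The process would then slide toward a plain kinetic resolution, and erythro material would build up from the 8R antipode. The rate gap between the antipodes may also be smaller than in the benzoin case.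

Two checks apply. Ketone sampled at partial conversion should still be racemic if the dynamic regime holds. The threo assignment should follow from an H7–H8 coupling larger than that of the erythro isomer.

The fallback fixes C8 from the chiral pool, sets out from 7 and comes back at 11.
- Bought methyl (R)-lactate is treated with MeNHOMe·HCl and i-PrMgCl in THF at −20 °C to give (R)-2-hydroxy-N-methoxy-N-methylpropanamide F1.
- Mitsunobu etherification of F1 with 7 (PPh3, DIAD, THF, 0 °C to rt) inverts the carbinol carbon and gives methyl 3-methoxy-4-{[(2S)-1-[methoxy(methyl)amino]-1-oxopropan-2-yl]oxy}benzoate F2.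
- 3,4,5-Trimethoxyphenylmagnesium bromide F3, made from bought 5-bromo-1,2,3-trimethoxybenzene and Mg in THF, is added to F2 at −40 °C. The chelating, α-oxygenated Weinreb amide should react ahead of the electron-rich benzoate ester, and the ketone is released only on the aq NH4Cl quench, giving 11.
- The same catalyst in acid-rich HCO2H/Et3N 5:2 at rt, with no free base, then reduces 11 as the matched substrate to 12.
- A C8–H too inert for the dynamic process is, for the same reason, configurationally safe in this sequence.

Risk 2, step 3. Electrophilic bromination of ring A at C2/C6, or a second bromination at C8, may compete with monobromination. The fallback replaces halogenation by hypervalent-iodine α-oxidation, sets out from 5 and comes back at 9. PhI(OH)OTs in MeCN at reflux gives racemic 1-oxo-1-(3,4,5-trimethoxyphenyl)propan-2-yl 4-methylbenzenesulfonate F4. Its tosylate is then displaced by 7 with K2CO3 in acetone at reflux.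

Risk 3, step 4. Base-induced loss of HBr from 6 followed by conjugate addition of the phenoxide at C9 would misplace the ether, and substitution at the secondary carbon may be sluggish. The fallback forms the C8–O bond under neutral redox-condensation conditions, sets out from 6 and comes back at 9. HCO2Na in MeOH at reflux gives racemic 1-oxo-1-(3,4,5-trimethoxyphenyl)propan-2-yl formate F5. This is methanolysed in the same pot to racemic 2-hydroxy-1-(3,4,5-trimethoxyphenyl)propan-1-one F6. Mitsunobu etherification of F6 with 7 (PPh3, DIAD, THF, 0 °C to rt) then gives 9.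

**Further compounds**
F1 | step 5 | (R)-2-hydroxy-N-methoxy-N-methylpropanamide | C[C@@H](O)C(=O)N(C)OC
F2 | step 5 | methyl 3-methoxy-4-{[(2S)-1-[methoxy(methyl)amino]-1-oxopropan-2-yl]oxy}benzoate | C[C@H](Oc1ccc(cc1OC)C(=O)OC)C(=O)N(C)OC
F3 | step 5 | 3,4,5-trimethoxyphenylmagnesium bromide | COc1cc([Mg]Br)cc(OC)c1OC
F4 | step 3 | racemic 1-oxo-1-(3,4,5-trimethoxyphenyl)propan-2-yl 4-methylbenzenesulfonate | CC(OS(=O)(=O)c1ccc(C)cc1)C(=O)c1cc(OC)c(OC)c(OC)c1
F5 | step 4 | racemic 1-oxo-1-(3,4,5-trimethoxyphenyl)propan-2-yl formate | CC(OC=O)C(=O)c1cc(OC)c(OC)c(OC)c1
F6 | step 4 | racemic 2-hydroxy-1-(3,4,5-trimethoxyphenyl)propan-1-one | CC(O)C(=O)c1cc(OC)c(OC)c(OC)c1
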